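The trap in these runs is to read the ring gap at 1.33 min as impurity holding ring back. Teal shows 13% and violet 17%, but that gap is 1.89 standard deviations of a difference, and at 3.00 min they read 27% and 27%.

| flask | starting material | protic impurity | remark | time |
|---|---|---|---|---|
| teal | 0.074 M | 0.020 M | run made earlier |  |
| violet | 0.10 M | 0.0098 M | run made earlier |  |
| Monday's | 0.15 M | 0.00600 M |  | 4.0 min |
| Sunday's | 0.10 M | 0.0200 M |  | 4.0 min |

| run | time / min | ring / % | starting material / % |
|---|---|---|---|
| teal | 0.250 | 4 | 85 |
| teal | 0.500 | 6 | 79 |
| teal | 1.33 | 13 | 57 |
| teal | 3.00 | 27 | 36 |
| violet | 0.250 | 6 | 93 |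
| violet | 0.500 | 9 | 79 |
| violet | 1.33 | 17 | 57 |
| violet | 3.00 | 27 | 38 |

(readings scatter by 1.5 percentage points)

- which one finishes higher in amount of ring, in percent of the starting material charged ("neither" within 2 percentage points) (Monday's / Sunday's / neither)
- amount of ring at the end, in percent of the starting material charged, Monday's
- amount of ring at the end, in percent of the starting material charged, Sunday's



Minutes of the meeting on Monday's and Sunday's flasks. The analyst reported that starting material in teal and violet stood level, 36% and 38% at 3.00 min, although impurity was 0.270 of the charge in teal and 0.0980 in violet. She summed the fraction of charge left over time, calling this the exposure, and read 1.78 min for teal and 1.81 min for violet. Pooled, ring over exposure read 0.150 min⁻¹. This ring formed per unit of exposure, the ring constant, is an apparent first-order rate constant.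

She then computed the correction: the exposure gap between the runs is worth 0.55 percentage points of ring, less than the margin of 2 points. Carrying the runs forward with a late decay of 0.259 min⁻¹, she expected about 31.9% in each flask, so neither. Her doubt was Monday's impurity, 0.0400 of the charge, below what either run covers.

The forecaster disagreed, naming Monday's at 35% against 31% for Sunday's: “The gap is small, but it favours Monday's.”

The flasks give neither: Monday's 30.7%, Sunday's 30.5%.

    starting material → ring (k = 0.00260 s⁻¹)
    2 starting material → open dimer (k = 0.0180 M⁻¹ s⁻¹)
    starting material + open dimer → open trimer (k = 0.0290 M⁻¹ s⁻¹)
    starting material + protic impurity → quenched substrate (k = 0.210 M⁻¹ s⁻¹)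

Sunday's flask gives an exposure of 2.12 min, which the ring constant turns into 31.8%, against 30.5% in the flask. In Sunday's, starting material has a half-life of 4.4 min by the ring step alone. In Sunday's, by the step to quenched substrate, its half-life is longer at these two moments: 9.4 min at 1.35 min, and 32 min at 4.00 min. A neighbour of Sunday's with 0.800 equiv of impurity holds 18.1% ring, which the ring constant reads back as an exposure less than Sunday's, at 1.21 min.

The runs are calculated from invented constants.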